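**Plan**

1. Atom labels used throughout: ring C1 (CMe2), C2 (CHBr), C3 (CH2), C4 (CHCl), C5 (alkylidene carbon), C6 (CHCl); side chain C7 (=CH) and C8 (CH2Br). Descriptors such as (4R) refer to these labels, and the C5=C7 geometry is given as "C8 cis to C4".
2. Retrosynthesis: C8–Br, C4–Cl, C6–Cl and C2–Br are traced back to C–O bonds (inverted at the three ring carbons) and C6 to a ketone. Quaternary C1 sits in the ring between the two oxygen-bearing carbons C6 and C2, so the only ring is cut at C1–C2: C1 is the fully substituted carbon of a C6 ketone enolate (made from a C1 bromide) and C2 is an aldehyde.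
3. The acyclic chain is cut at C5–C6 (C5 vinyllithium plus an isobutyric Weinreb amide) and at C4–C5 (acetylide plus a C2–C4 Weinreb amide).
4. Forward: the chain C2–C3–C4–C5–C7–C8 is joined as an ynone, hydrostannation fixes the alkene geometry, C6 and C1 are added by acylation, C1 is brominated, the six-membered ring is closed at C1–C2, and the halogens are installed last.
5. Stereochemistry: C4 comes from a CBS reduction, C2 from the ring closure under control of C4, C6 from hydride addition anti to the C2 and C4 substituents; each carbinol then becomes its halide with inversion.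

Key step: step 9

Assumption: silyl ether 3 and amide 9 are taken as catalogue compounds; each is otherwise one routine step from propargyl alcohol or isobutyryl chloride.

**Route**

Step 1
Reactants: 1 methyl 3,3-dimethoxypropanoate
Product: 2 N-methoxy-N-methyl-3,3-dimethoxypropanamide
Conditions: MeNHOMe·HCl, i-PrMgCl, THF, −20 °C
Reagents that add atoms: N,O-dimethylhydroxylamine hydrochloride, CNOC.Cl
Why: Aminolysis of the ester by the magnesium amide (Weinreb amide formation) is fast at low temperature, where the acetal is inert.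

Step 2
Reactants: 2 N-methoxy-N-methyl-3,3-dimethoxypropanamide; 3 tert-butyldiphenyl(prop-2-yn-1-yloxy)silane
Product: 5 6-(tert-butyldiphenylsilyloxy)-1,1-dimethoxyhex-4-yn-3-one, via lithium acetylide 4 (not isolated)
Conditions: n-BuLi, THF, −78 °C; then 2, −78 → 0 °C
Reagents that add atoms: none
Why: Acylation of the lithium acetylide by the Weinreb amide (Weinreb ketone synthesis) stops at the ynone because the chelated tetrahedral adduct survives until work-up, and it forms the C4–C5 bond.

Step 3
Reactants: 5 6-(tert-butyldiphenylsilyloxy)-1,1-dimethoxyhex-4-yn-3-one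
Product: 6 (E)-6-(tert-butyldiphenylsilyloxy)-1,1-dimethoxy-4-(tributylstannyl)hex-4-en-3-one (tin on C5; C8 cis to C4)
Conditions: Bu3SnH, Pd(PPh3)4 (cat.), THF, 0 °C → rt
Reagents that add atoms: tributyltin hydride, CCCC[SnH](CCCC)CCCC
Why: Palladium-catalysed hydrostannation of an ynone is a syn addition that places tin on the carbon alpha to the carbonyl, so hydrogen goes to C7 and C8 ends up cis to C4 on the new C5=C7 bond.

Step 4
Reactants: 6 (E)-6-(tert-butyldiphenylsilyloxy)-1,1-dimethoxy-4-(tributylstannyl)hex-4-en-3-one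
Product: 7 (3R,4E)-6-(tert-butyldiphenylsilyloxy)-1,1-dimethoxy-4-(tributylstannyl)hex-4-en-3-ol (4R in route labels)
Conditions: (S)-1-methyl-3,3-diphenyltetrahydro-1H,3H-pyrrolo[1,2-c][1,3,2]oxazaborole (20 mol %), catecholborane, toluene, −78 °C
Reagents that add atoms: none
Why: In this Corey–Bakshi–Shibata reduction the alpha-stannylvinyl group acts as the large and the CH2CH(OMe)2 chain as the small ketone substituent, so the (S)-oxazaborolidine should deliver hydride to the face that gives the (4R)-carbinol.

Step 5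
Reactants: 7 (3R,4E)-6-(tert-butyldiphenylsilyloxy)-1,1-dimethoxy-4-(tributylstannyl)hex-4-en-3-ol
Product: 8 (3R,4E)-3-(tert-butyldimethylsilyloxy)-6-(tert-butyldiphenylsilyloxy)-1,1-dimethoxy-4-(tributylstannyl)hex-4-ene
Conditions: TBSCl, imidazole, DMAP (cat.), DMF, rt
Reagents that add atoms: tert-butyldimethylsilyl chloride, CC(C)(C)[Si](C)(C)Cl
Why: Silylation of the secondary alcohol under imidazole conditions spares the vinylstannane and the acetal, and puts at C4 the bulky, poorly coordinating ether that the ring closure relies on.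

Step 6
Reactants: 8 (3R,4E)-3-(tert-butyldimethylsilyloxy)-6-(tert-butyldiphenylsilyloxy)-1,1-dimethoxy-4-(tributylstannyl)hex-4-ene; 9 N-methoxy-N,2-dimethylpropanamide
Product: 11 (4E)-4-[(1R)-1-(tert-butyldimethylsilyloxy)-3,3-dimethoxypropyl]-6-(tert-butyldiphenylsilyloxy)-2-methylhex-4-en-3-one, via vinyllithium 10 (not isolated)
Conditions: n-BuLi, THF, −78 °C; then 9, −78 → −20 °C
Reagents that add atoms: none
Why: Tin–lithium exchange proceeds with retention of alkene geometry and the vinyllithium is acylated once by the Weinreb amide (Weinreb ketone synthesis), forming the C5–C6 bond with C8 trans to the new carbonyl.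

Step 7
Reactants: 11 (4E)-4-[(1R)-1-(tert-butyldimethylsilyloxy)-3,3-dimethoxypropyl]-6-(tert-butyldiphenylsilyloxy)-2-methylhex-4-en-3-one
Product: 13 (4E)-2-bromo-4-[(1R)-1-(tert-butyldimethylsilyloxy)-3,3-dimethoxypropyl]-6-(tert-butyldiphenylsilyloxy)-2-methylhex-4-en-3-one, via trimethylsilyl dienol ether 12 (not isolated)
Conditions: LiN(SiMe3)2, Me3SiCl, THF, −78 °C; then NBS, THF, −78 → 0 °C
Reagents that add atoms: N-bromosuccinimide, O=C1CCC(=O)N1Br
Why: C1–H is the only alpha-hydrogen of the ketone (C8 lies trans to the carbonyl, so gamma-deprotonation is not expected), so the silyl dienol ether forms regiospecifically and its electrophilic bromination by NBS gives the tertiary alpha-bromo ketone.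

Step 8
Reactants: 13 (4E)-2-bromo-4-[(1R)-1-(tert-butyldimethylsilyloxy)-3,3-dimethoxypropyl]-6-(tert-butyldiphenylsilyloxy)-2-methylhex-4-en-3-one
Product: 14 (3R,4E)-4-(2-bromo-2-methylpropanoyl)-3-(tert-butyldimethylsilyloxy)-6-(tert-butyldiphenylsilyloxy)hex-4-enal
Conditions: Et3SiOTf, 2,4,6-collidine, CH2Cl2, 0 °C; then H2O
Reagents that add atoms: water, O
Why: Silyl triflate–collidine cleavage of a dimethyl acetal (collidinium salt, hydrolysed on work-up) is a non-acidic acetal deprotection that leaves both silyl ethers, the bromo ketone (no alpha-hydrogen left) and the beta-silyloxy aldehyde intact.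

Step 9
Reactants: 14 (3R,4E)-4-(2-bromo-2-methylpropanoyl)-3-(tert-butyldimethylsilyloxy)-6-(tert-butyldiphenylsilyloxy)hex-4-enal
Product: 16 (3R,5R,6E)-5-(tert-butyldimethylsilyloxy)-6-[2-(tert-butyldiphenylsilyloxy)ethylidene]-3-hydroxy-2,2-dimethylcyclohexan-1-one (2R,4R in route labels; C2 hydroxyl trans to the C4 silyloxy group), via samarium enolate 15 (not isolated)
Conditions: SmI2 (2.2 equiv), THF, −78 °C, high dilution
Reagents that add atoms: none
Why: Divalent samarium passes two electrons to the weak tertiary alpha-keto C1–Br bond and gives the trivalent samarium enolate 15, a cross-conjugated dienolate that is nucleophilic only at C1 and adds to the tethered C2 aldehyde, forming the C1–C2 bond and the carbocycle. The closest known reaction type is the SmI2-promoted intramolecular Reformatsky (reductive aldol) cyclisation of alpha-halo ketones onto aldehydes. The ring closes in the 6-(enolendo)-exo-trig mode, a favoured closure for enolates. The new C2 stereocentre is controlled by C4: samarium bridges the enolate and aldehyde oxygens, which holds the C2 oxygen axial on the forming chair, and the bulky, poorly coordinating silyl ether at C4 cannot occupy the syn-axial site pointing at the metal, so the carbinol should form trans to the C4 silyloxy group, (2R). This trans aldol is also the more stable one (equatorial C2 hydroxyl, axial C4 silyloxy group free of allylic strain with C8), so any retro-aldol equilibration of the samarium aldolate leads to the same isomer. The step needs reduction of the bromide in preference to the aldehyde and the enone, which is secured by the much faster electron transfer to an alpha-bromo ketone at −78 °C with only two equivalents of SmI2; C1 has no hydrogen, so the aldol cannot dehydrate, and the C5=C7 geometry is not touched.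

Step 10
Reactants: 16 (3R,5R,6E)-5-(tert-butyldimethylsilyloxy)-6-[2-(tert-butyldiphenylsilyloxy)ethylidene]-3-hydroxy-2,2-dimethylcyclohexan-1-one
Product: 17 (3S,5R,6E)-3-bromo-5-(tert-butyldimethylsilyloxy)-6-[2-(tert-butyldiphenylsilyloxy)ethylidene]-2,2-dimethylcyclohexan-1-one (2S,4R in route labels; bromine cis to the C4 silyloxy group)
Conditions: CBr4, P(n-C8H17)3, pyridine, toluene, 70 °C
Reagents that add atoms: carbon tetrabromide, BrC(Br)(Br)Br
Why: In this Appel bromination the C2 oxyphosphonium, axial in the reacting chair, is displaced by bromide in an SN2 reaction with inversion; the C6 carbonyl on the neighbouring C1 disfavours ionisation and methyl shift, and C1 has no hydrogen for elimination toward the ketone.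

Step 11
Reactants: 17 (3S,5R,6E)-3-bromo-5-(tert-butyldimethylsilyloxy)-6-[2-(tert-butyldiphenylsilyloxy)ethylidene]-2,2-dimethylcyclohexan-1-one
Product: 18 (1R,3S,5R,6Z)-3-bromo-5-(tert-butyldimethylsilyloxy)-6-[2-(tert-butyldiphenylsilyloxy)ethylidene]-2,2-dimethylcyclohexan-1-ol (2S,4R,6R in route labels; all three ring substituents cis; C8 still cis to C4)
Conditions: NaBH4, CeCl3·7H2O, MeOH, −78 °C
Reagents that add atoms: none
Why: Luche reduction gives clean 1,2-reduction of the enone, and in either chair hydride should add to the ring face opposite the C2 bromine and the C4 silyloxy group, placing the new C6 hydroxyl cis to both.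

Step 12
Reactants: 18 (1R,3S,5R,6Z)-3-bromo-5-(tert-butyldimethylsilyloxy)-6-[2-(tert-butyldiphenylsilyloxy)ethylidene]-2,2-dimethylcyclohexan-1-ol
Product: 19 (1R,2E,3R,5S)-5-bromo-2-[2-(tert-butyldiphenylsilyloxy)ethylidene]-4,4-dimethylcyclohexane-1,3-diol (2S,4R,6R in route labels)
Conditions: CSA (cat.), MeOH/CH2Cl2, 0 °C → rt
Reagents that add atoms: none
Why: Acid-catalysed methanolysis (silyl ether cleavage) removes the secondary TBS ether much faster than the primary TBDPS ether, and the allylic alcohols should not ionise because the alkene is flanked by electron-withdrawing groups.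

Step 13
Reactants: 19 (1R,2E,3R,5S)-5-bromo-2-[2-(tert-butyldiphenylsilyloxy)ethylidene]-4,4-dimethylcyclohexane-1,3-diol
Product: 20 (1E,2S,4S,6S)-4-bromo-1-[2-(tert-butyldiphenylsilyloxy)ethylidene]-2,6-dichloro-3,3-dimethylcyclohexane (2S,4S,6S in route labels)
Conditions: PPh3, Cl3CC(O)CCl3, CH2Cl2, 0 °C → rt
Reagents that add atoms: hexachloroacetone, ClC(Cl)(Cl)C(=O)C(Cl)(Cl)Cl
Why: Appel-type chlorination with PPh3 and hexachloroacetone converts allylic alcohols into unrearranged chlorides by SN2 displacement of the oxyphosphonium with inversion, which turns the (4R,6R)-diol into the (4S,6S)-dichloride with both chlorines trans to the bromine.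

Step 14
Reactants: 20 (1E,2S,4S,6S)-4-bromo-1-[2-(tert-butyldiphenylsilyloxy)ethylidene]-2,6-dichloro-3,3-dimethylcyclohexane
Product: 21 (2E)-2-[(2S,4S,6S)-4-bromo-2,6-dichloro-3,3-dimethylcyclohexylidene]ethan-1-ol
Conditions: HF·pyridine, pyridine, THF, 0 °C → rt
Reagents that add atoms: none
Why: Fluoride desilylation under buffered, non-basic conditions frees the primary allylic alcohol without elimination or substitution of the three halides.

Step 15
Reactants: 21 (2E)-2-[(2S,4S,6S)-4-bromo-2,6-dichloro-3,3-dimethylcyclohexylidene]ethan-1-ol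
Product: 22 (1E,2S,4S,6S)-4-bromo-1-(2-bromoethylidene)-2,6-dichloro-3,3-dimethylcyclohexane
Conditions: CBr4, PPh3, CH2Cl2, 0 °C
Reagents that add atoms: carbon tetrabromide, BrC(Br)(Br)Br
Why: Appel bromination of a primary allylic alcohol is a fast SN2 reaction at 0 °C; C5 is fully substituted, so allylic transposition is not expected, and the hindered ring halides are inert under these conditions.

**Compound list**

1 | methyl 3,3-dimethoxypropanoate | COC(OC)CC(=O)OC | starting material
2 | N-methoxy-N-methyl-3,3-dimethoxypropanamide | COC(OC)CC(=O)N(C)OC | intermediate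
3 | tert-butyldiphenyl(prop-2-yn-1-yloxy)silane | C#CCO[Si](c1ccccc1)(c1ccccc1)C(C)(C)C | starting material
4 | lithium acetylide of 3, [3-(tert-butyldiphenylsilyloxy)prop-1-yn-1-yl]lithium | [Li]C#CCO[Si](c1ccccc1)(c1ccccc1)C(C)(C)C | intermediate
5 | 6-(tert-butyldiphenylsilyloxy)-1,1-dimethoxyhex-4-yn-3-one | COC(OC)CC(=O)C#CCO[Si](c1ccccc1)(c1ccccc1)C(C)(C)C | intermediate
6 | (E)-6-(tert-butyldiphenylsilyloxy)-1,1-dimethoxy-4-(tributylstannyl)hex-4-en-3-one | COC(OC)CC(=O)/C(=C\CO[Si](c1ccccc1)(c1ccccc1)C(C)(C)C)[Sn](CCCC)(CCCC)CCCC | intermediate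
7 | (3R,4E)-6-(tert-butyldiphenylsilyloxy)-1,1-dimethoxy-4-(tributylstannyl)hex-4-en-3-ol | COC(OC)C[C@@H](O)/C(=C\CO[Si](c1ccccc1)(c1ccccc1)C(C)(C)C)[Sn](CCCC)(CCCC)CCCC | intermediate
8 | (3R,4E)-3-(tert-butyldimethylsilyloxy)-6-(tert-butyldiphenylsilyloxy)-1,1-dimethoxy-4-(tributylstannyl)hex-4-ene | COC(OC)C[C@@H](O[Si](C)(C)C(C)(C)C)/C(=C\CO[Si](c1ccccc1)(c1ccccc1)C(C)(C)C)[Sn](CCCC)(CCCC)CCCC | intermediate
9 | N-methoxy-N,2-dimethylpropanamide | CC(C)C(=O)N(C)OC | starting material
10 | vinyllithium from 8 (lithium on C5 in place of tin, geometry and 4R retained) | COC(OC)C[C@@H](O[Si](C)(C)C(C)(C)C)/C(=C\CO[Si](c1ccccc1)(c1ccccc1)C(C)(C)C)[Li] | intermediate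
11 | (4E)-4-[(1R)-1-(tert-butyldimethylsilyloxy)-3,3-dimethoxypropyl]-6-(tert-butyldiphenylsilyloxy)-2-methylhex-4-en-3-one | COC(OC)C[C@@H](O[Si](C)(C)C(C)(C)C)/C(=C\CO[Si](c1ccccc1)(c1ccccc1)C(C)(C)C)C(=O)C(C)C | intermediate
12 | trimethylsilyl dienol ether of 11 (C1=C6 enol ether, 4R, C8 cis to C4) | COC(OC)C[C@@H](O[Si](C)(C)C(C)(C)C)/C(=C\CO[Si](c1ccccc1)(c1ccccc1)C(C)(C)C)C(O[Si](C)(C)C)=C(C)C | intermediate
13 | (4E)-2-bromo-4-[(1R)-1-(tert-butyldimethylsilyloxy)-3,3-dimethoxypropyl]-6-(tert-butyldiphenylsilyloxy)-2-methylhex-4-en-3-one | COC(OC)C[C@@H](O[Si](C)(C)C(C)(C)C)/C(=C\CO[Si](c1ccccc1)(c1ccccc1)C(C)(C)C)C(=O)C(C)(C)Br | intermediate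
14 | (3R,4E)-4-(2-bromo-2-methylpropanoyl)-3-(tert-butyldimethylsilyloxy)-6-(tert-butyldiphenylsilyloxy)hex-4-enal | O=CC[C@@H](O[Si](C)(C)C(C)(C)C)/C(=C\CO[Si](c1ccccc1)(c1ccccc1)C(C)(C)C)C(=O)C(C)(C)Br | intermediate
15 | samarium enolate of 14 (O–SmI2 on C6, C1=C6, trivalent samarium) | O=CC[C@@H](O[Si](C)(C)C(C)(C)C)/C(=C\CO[Si](c1ccccc1)(c1ccccc1)C(C)(C)C)C(O[Sm](I)I)=C(C)C | intermediate
16 | (3R,5R,6E)-5-(tert-butyldimethylsilyloxy)-6-[2-(tert-butyldiphenylsilyloxy)ethylidene]-3-hydroxy-2,2-dimethylcyclohexan-1-one | CC1(C)[C@H](O)C[C@@H](O[Si](C)(C)C(C)(C)C)/C(=C\CO[Si](c2ccccc2)(c2ccccc2)C(C)(C)C)C1=O | intermediate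
17 | (3S,5R,6E)-3-bromo-5-(tert-butyldimethylsilyloxy)-6-[2-(tert-butyldiphenylsilyloxy)ethylidene]-2,2-dimethylcyclohexan-1-one | CC1(C)[C@@H](Br)C[C@@H](O[Si](C)(C)C(C)(C)C)/C(=C\CO[Si](c2ccccc2)(c2ccccc2)C(C)(C)C)C1=O | intermediate
18 | (1R,3S,5R,6Z)-3-bromo-5-(tert-butyldimethylsilyloxy)-6-[2-(tert-butyldiphenylsilyloxy)ethylidene]-2,2-dimethylcyclohexan-1-ol | CC1(C)[C@@H](Br)C[C@@H](O[Si](C)(C)C(C)(C)C)/C(=C\CO[Si](c2ccccc2)(c2ccccc2)C(C)(C)C)[C@H]1O | intermediate
19 | (1R,2E,3R,5S)-5-bromo-2-[2-(tert-butyldiphenylsilyloxy)ethylidene]-4,4-dimethylcyclohexane-1,3-diol | CC1(C)[C@@H](Br)C[C@@H](O)/C(=C\CO[Si](c2ccccc2)(c2ccccc2)C(C)(C)C)[C@H]1O | intermediate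
20 | (1E,2S,4S,6S)-4-bromo-1-[2-(tert-butyldiphenylsilyloxy)ethylidene]-2,6-dichloro-3,3-dimethylcyclohexane | CC1(C)[C@@H](Br)C[C@H](Cl)/C(=C\CO[Si](c2ccccc2)(c2ccccc2)C(C)(C)C)[C@@H]1Cl | intermediate
21 | (2E)-2-[(2S,4S,6S)-4-bromo-2,6-dichloro-3,3-dimethylcyclohexylidene]ethan-1-ol | CC1(C)[C@@H](Br)C[C@H](Cl)/C(=C\CO)[C@@H]1Cl | intermediate
22 | (1E,2S,4S,6S)-4-bromo-1-(2-bromoethylidene)-2,6-dichloro-3,3-dimethylcyclohexane | CC1(C)[C@@H](Br)C[C@H](Cl)/C(=C\CBr)[C@@H]1Cl | target

**Step count and risks**

Total step count: 15. Longest linear sequence: 15 steps (1 → 22); 3 and 9 enter as purchased reagents.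

Steps most likely to fail:

Step 13 (double chlorination). Chloride may attack C7 with allylic transposition, substitution at C6 next to the quaternary C1 may be slow, and the syn diol may be bridged by phosphorus instead of being activated twice. The fallback separates the two displacements and uses chloro-iminium instead of phosphonium activation. It sets out from 18, in which only the C6 hydroxyl is free. 1-Chloro-N,N,2-trimethylprop-1-en-1-amine in CH2Cl2 should give, with inversion, the C6 chloride F1 with the C4 silyl ether still in place. Acid methanolysis (CSA, MeOH) then frees the C4 alcohol F2, and a second treatment with the same chloroenamine chlorinates C4 with inversion and comes back to the route at 20.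

Step 10 (bromination at C2). Elimination toward C3 or migration of a C1 methyl group may outrun substitution at the hindered neopentyl-type carbon. The fallback replaces the one-pot phosphonium activation by an isolable sulfonate. It sets out from 16, which is converted (ClCH2SO2Cl, pyridine, CH2Cl2, 0 °C) into the C2 chloromethanesulfonate F3. This is displaced in a separate SN2 step by bromide (LiBr, DMF, 50 °C) with inversion and comes back to the route at 17.

Step 9 (ring closure). Facial selectivity in the addition to the aldehyde may be poor, giving part of the material as the C2 epimer. The fallback keeps the ring closure and resets C2 under reagent control. It sets out from 14, which is cyclised as in step 9. The mixture of 16 and its C2 epimer F4 is oxidised (Dess–Martin periodinane, CH2Cl2) to the single 1,3-diketone F5. Its saturated, less hindered C2 carbonyl is then reduced by a CBS reduction ((S)-oxazaborolidine, catecholborane, −78 °C; the quaternary C1 side acts as the large group) to the (2R)-alcohol, coming back to the route at 16.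

**Further compounds**

F1 | step 13 | C6 chloride of 18 with the C4 silyl ether kept (2S,4R,6S in route labels) | CC1(C)[C@@H](Br)C[C@@H](O[Si](C)(C)C(C)(C)C)/C(=C\CO[Si](c2ccccc2)(c2ccccc2)C(C)(C)C)[C@@H]1Cl
F2 | step 13 | C4 alcohol from F1 (2S,4R,6S in route labels) | CC1(C)[C@@H](Br)C[C@@H](O)/C(=C\CO[Si](c2ccccc2)(c2ccccc2)C(C)(C)C)[C@@H]1Cl
F3 | step 10 | C2 chloromethanesulfonate of 16 (2R,4R in route labels) | CC1(C)[C@H](OS(=O)(=O)CCl)C[C@@H](O[Si](C)(C)C(C)(C)C)/C(=C\CO[Si](c2ccccc2)(c2ccccc2)C(C)(C)C)C1=O
F4 | step 9 | C2 epimer of 16 (2S,4R in route labels) | CC1(C)[C@@H](O)C[C@@H](O[Si](C)(C)C(C)(C)C)/C(=C\CO[Si](c2ccccc2)(c2ccccc2)C(C)(C)C)C1=O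
F5 | step 9 | 1,3-diketone from 16 and F4 (C2 and C6 carbonyls, 4R) | CC1(C)C(=O)C[C@@H](O[Si](C)(C)C(C)(C)C)/C(=C\CO[Si](c2ccccc2)(c2ccccc2)C(C)(C)C)C1=O
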